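The ratio to read first is that of two rise constants. After 0.167 min, with no product read in either run, beta's reading of open intermediate gives a first-order rise constant 1.44 times eta's, on twice the catalyst. On the list of suspects, free catalyst turns starting material into open intermediate, and open intermediate goes on through catalyst intermediate, with partner, to product.

| flask | starting material | partner | free catalyst | remark | time |
|---|---|---|---|---|---|
| eta | 0.063 M | 0.55 equiv | 0.19 mol% | run made earlier |  |
| epsilon | 0.063 M | 2.2 equiv | 0.19 mol% | run made earlier |  |
| beta | 0.063 M | 1.1 equiv | 0.38 mol% | run made earlier |  |
| flask | 0.063 M | 1.10 equiv | 0.19 mol% |  | 3.0 min |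

| run | time / min | open intermediate / % | product / % |
|---|---|---|---|
| eta | 0.167 | 77 | 0 |
| eta | 0.250 | 87 | 0 |
| eta | 0.417 | 95 | 2 |
| eta | 0.667 | 98 | 2 |
| eta | 1.00 | 102 | 3 |
| eta | 2.00 | 96 | 2 |
| eta | 3.00 | 97 | 7 |
| epsilon | 0.167 | 77 | 0 |
| epsilon | 0.250 | 85 | 1 |
| epsilon | 0.417 | 95 | 4 |
| epsilon | 0.667 | 95 | 6 |
| epsilon | 1.00 | 95 | 6 |
| epsilon | 2.00 | 84 | 12 |
| epsilon | 3.00 | 82 | 23 |
| beta | 0.167 | 88 | 0 |
| beta | 0.333 | 98 | 4 |
| beta | 0.667 | 97 | 1 |
| beta | 1.33 | 92 | 8 |
| beta | 3.00 | 84 | 14 |

(each reading ± 1.5 percentage points)

- what was read earlier has a scatter of 1.5 percentage points, one standard deviation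
- on the list of suspects stand: 2 free catalyst <-> resting dimer; starting material + free catalyst -> free catalyst + open intermediate; free catalyst + open intermediate <-> catalyst intermediate; partner + catalyst intermediate -> free catalyst + product

- time up to 3.0 min at which open intermediate stands highest
- the amount of open intermediate, in percent of the starting material charged, at that time
- earliest time at which at least nineteen twentieths of that best amount are there, in min
- latest time at which they still are, in min

Two chemists dispute how c(free catalyst) follows the charge. Their measure reads 0.529: it is the catalyst order, the power of the catalyst charge that a rate through free catalyst follows. The first chemist takes the whole charge to work as free catalyst, which means order 1, and notes that the reading rests on two points with a scatter of 1.5 percentage points. The second takes free catalyst to stand in balance with resting dimer, so that c(free catalyst) follows the square root of the charge, order 0.5, and notes that the reading lies closer to this.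

They agree on the rise. Eta and epsilon read 77% and 77% at 0.167 min, on 0.55 equiv and 2.2 equiv of partner, so the flask, on eta's loading, should fill as eta did, reaching a plateau near 98% at 0.667 min.

They part on the drain. The flask is beta with half its catalyst, and beta reads 14% of product at 3.00 min. The first chemist divides this by two and expects 7.00% in the flask; the second divides by two raised to the order and expects 9.70%. At a steady drain, the margin of 5.00% lasts 2.14 min for the first and 1.55 min for the second. Counted from the plateau, the flask's window, the stretch within that margin of the best, closes near 2.81 min or near 2.21 min. I side with the second.

The forecast, on “square-root behaviour”, puts the highest open intermediate at 0.7 min with 96.5%, and the window from 0.37 min to 2.2 min.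

The flask has its highest open intermediate at 0.666 min with 97.2%, and its window runs from 0.337 min to 2.08 min.

    2 free catalyst ⇌ resting dimer, settled at all times (K = 32000 M⁻¹)
    starting material + free catalyst → free catalyst + open intermediate (k = 3900 M⁻¹ s⁻¹)
    free catalyst + open intermediate ⇌ catalyst intermediate (K = 7.60 M⁻¹, k = 330 M⁻¹ s⁻¹)
    partner + catalyst intermediate → free catalyst + product (k = 42.0 M⁻¹ s⁻¹)

The flask's window closes nearer the second reckoning than the first, with 10.8% of product at 3.00 min. At 0.666 min the flask holds 27.9% of its catalyst free, 12.2% as catalyst intermediate and 59.8% as resting dimer, the resting state, and the binding constant of resting dimer times the c(free catalyst) of the charge is 3.8; in that balance, order 1 belongs where this product lies far below one. The neighbour with 0.25 M of starting material, on the same loading, carries 3.97 times the catalyst concentration, so the order gives 2.07 times the c(free catalyst); at 3.00 min it holds 15.4% of its catalyst free, against 28.1% in the flask, which is 2.17 times the concentration.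

Readings and results stem from a simulated flask on assumed constants, and the scatter is random.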